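Abbreviations: MOM = methoxymethyl (CH2OCH3); prenyl = 3-methylbut-2-enyl; TIPS = triisopropylsilyl; TBS = tert-butyldimethylsilyl; Bpin = 4,4,5,5-tetramethyl-1,3,2-dioxaborolan-2-yl. Compound numbers are those of the steps and of the compound list.

## Analysis of the target

Isoangustone A 24 is an isoflavone. A benzene ring A is fused through C4a and C8a to a 4-pyranone ring C (O1, C2, C3, C4), and C3 carries a second benzene ring B. Ring A has hydroxyl groups at C5 and C7 with a prenyl group between them at C6. Ring B is a catechol (C3'-OH, C4'-OH) with a second prenyl group at C5', next to the C4' oxygen. There is no stereocentre, and both side-chain alkenes end in a gem-dimethyl group, so no alkene geometry has to be controlled. The sensitive functions are the two trisubstituted alkenes, each next to a phenol that adds to it under acid to give a chroman, and the air-sensitive catechol. Together they exclude hydrogenolysis, strong acid, late electrophilic halogenation and quinone oxidants. The difficulty is regiochemical (prenyl at C6 and not C8 of a phloroglucinol-type ring, prenyl beside one particular oxygen of the catechol), and the oxidised pyranone must be built without touching the prenyl groups. The plan rests on C4: a lone carbonyl carbon bonded to the aryl carbon C4a and to C3, which carries ring B and the one-carbon unit C2. This is the pattern left when carbon monoxide 18 is inserted between an aryl halide and a 1-arylvinyl nucleophile, after which O1 only has to add to C2.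

## Retrosynthetic reasoning

**Unmasking the phenols (24 from 23).** The four O–CH2 acetal bonds at O5, O7, O3' and O4' are cut last. The free catechol and the phenols beside the prenyl groups are the most fragile parts of 24, so they are carried as MOM ethers throughout. The forward reaction must cleave four acetals without letting a liberated phenol add to the neighbouring alkene.

**The C2=C3 double bond (23 from 22 from 21).** Removing this unsaturation gives the isoflavanone 21, whose ring can be closed by a simple conjugate addition. Aromatising ring C late keeps the carbon skeleton assembly free of oxidants. The forward reaction is a dehydrogenation through the silyl enol ether 22, which needs neither a quinone nor a halogen and so spares the prenyl groups.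

**The O1–C2 bond (21 from 19 via 20).** Cutting O1–C2 opens ring C to an aryl vinyl ketone in which the O1 oxygen is a silyl ether. The cut is made here because the open compound 19 has both carbon–carbon bonds of C4 exposed for a carbonylative disconnection. In the forward direction desilylation must release the phenoxide of 20, which adds to the enone terminus in a 6-endo-trig oxa-Michael closure.

**The two bonds to C4 (19 from 9, 17 and 18).** C4a–C4 and C4–C3 are cut together. This gives an aryl iodide 9, an alkenylboronate 17 and carbon monoxide 18 as the carbonyl carbon. Cutting C3–C1' instead would require a preformed, prenylated 3-halochromone, whose ring would have to be built first. Here each aromatic ring is finished separately and the ketone is created in the union. The forward reaction must insert 18 into the aryl–palladium bond before the boronate transfers its alkenyl group.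

**Ring A iodide (9 from 8 from 7).** The O–Si bond and then the C–I bond are cut. Phenol 7 has a mirror plane through the hydroxyl carbon and the prenyl-bearing carbon, so its two ortho positions are identical and the para position is blocked. Electrophilic iodination can therefore give only 8.

**Ring A prenyl group (7 from 6 from 3 and 4 via 5, 3 from 2 from 1).** The aryl–CH2 bond is cut at the carbon lying between the two MOM oxygens. That carbon is the cooperative site for directed ortho-metalation, so aryllithium 5 forms there and is alkylated by 4. The third oxygen is held as a bulky, non-directing silyl ether (3), which is why 2 is silylated before metalation and desilylated afterwards. Compound 2 comes from the symmetric triol 1 by double acetalisation.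

**Ring B boronate (17 from 15 and 16, 15 from 13 and 14, 13 from 11 and 12, 11 from 10).** The C–B bond is cut to the terminal alkyne 15 and diboron 16. The boron must go to the internal carbon so that the terminal carbon becomes C2 of ring C. The alkyne comes from aldehyde 13 by one-carbon homologation with 14. The aryl–prenyl bond of 13 is cut at the C–Br bond of 11, which fixes the prenyl position beside the C4' oxygen. Compound 11 is the bis-MOM ether of the bromocatechol aldehyde 10.

## Alternatives that were turned down

**Alternative 1:** anodic catechol oxidation with enaminone addition.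
- Disconnection: C3–C1' and O1–C2. Ring A arrives as the enaminone A1 (its aminovinyl carbon becomes C2, its alpha carbon C3) and ring B as the unprotected prenylcatechol A2.
- Forward key step: A2 is oxidised at a carbon anode at controlled potential to the ortho-quinone A3. The alpha carbon of A1 adds to A3 in conjugate fashion, the adduct re-aromatises, and the ring A phenol displaces the amine at the iminium carbon. This closes ring C and gives A4 directly at the isoflavone oxidation level.
- For: no protecting groups on ring B, electrons as the only oxidant, and ring C formed aromatic in one operation. On step count after fragment union it is stronger than the chosen route, which needs steps 12 to 14 for the same result.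
- Against: A3 has two conjugate positions, and only attack at the one para to the carbonyl remote from the prenyl group gives the 3',4'-dihydroxy-5'-prenyl pattern. Only a modest steric and electronic bias decides this. A3 also has an allylic, benzylic CH2 beside a quinone carbonyl and can tautomerise to a quinone methide and cyclise. A1 and A4 are electron-rich phenols with oxidation potentials close to that of A2, so over-oxidation at the electrode is likely.
- Comparison: the chosen route fixes C1' through the formyl carbon of 10 and the boron-bearing carbon of 17, so ring B regiochemistry is not left to a quinone. No oxidant stronger than Pd(OAc)2 meets the phenol ethers or the prenyl groups.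

**Alternative 2:** double aromatic Claisen shift of two tertiary allyl ethers.
- Disconnection: the C6–CH2 and C5'–CH2 bonds. Both prenyl groups are traced back to 1,1-dimethylallyl groups on O5 and O4' of a preformed isoflavone, A5.
- Forward key step: A5 is heated in a neutral high-boiling solvent. Two [3,3] shifts carry each tertiary allyl group to the free ortho carbon with allyl inversion, so that linear prenyl groups appear in A6.
- For: no metal, both prenyl groups placed at once, and only one hydrogen-bearing ortho carbon on each ring (C6 and C5'). In avoiding organolithium and organotin steps it is stronger than the chosen route.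
- Against: A5 needs tertiary ethers on the two least convenient oxygens. O5 is hydrogen-bonded to the C4 carbonyl and is the weakest nucleophile of the four. O4' has to be told apart from O3' inside a catechol while O7 and O3' carry MOM groups. This runs against the natural reactivity order and costs a long protecting-group sequence on a core that must be made first. Tertiary allyl aryl ethers are made indirectly and fragment on heating. C4a is also ortho to O5, and a shift there followed by a Cope step would deliver the group to C8. The phenols set free beside the new prenyl groups can add to them at the rearrangement temperature.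
- Comparison: once A5 is counted in full the step economy is no better. The chosen route forms each aryl–prenyl bond at a position fixed by symmetry (step 3) or by a C–Br bond (step 8) and never heats a free ortho-prenylphenol.

**Alternative 3:** photogenerated quinoketene cycloaddition with a ring B enol ether.
- Disconnection: C3–C4 and O1–C2. Ring A with its carbonyl carbon arrives as the benzodioxinone A7 and ring B as the enol ether A9.
- Forward key step: irradiation of A7 expels the ketone of its acetonide and leaves the quinoketene A8. The beta carbon of A9 attacks the ketene carbon and the ring oxygen closes on the resulting oxocarbenium ion, a formal [4+2] addition that gives the 2-methoxychromanone A10 (trans, racemic).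
- For: neutral, reagent-free ring construction. A10 already has the isoflavone oxidation level and needs only loss of its C2 alkoxy group, whereas the chosen route needs a dehydrogenation. On this point it is stronger.
- Against: ketenes such as A8 are normally trapped by O–H and N–H nucleophiles, and capture by an enol ether is far less secure. The two donor oxygens of A8 lower its electrophilicity. A9 is a styrene chromophore absorbing in the same region, so E/Z isomerisation and [2+2] reactions compete. The prenyl alkenes are further 2π partners. A7 also poses the same regiochemical problem as 9 (prenyl at the future C6), so nothing is saved in the ring A fragment.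
- Comparison: the chosen coupling is thermal, catalytic and follows a well-charted cycle. The price is steps 13 and 14.

Key step: step 11

Remark on the chemistry: isoflavanone 21 is formed as a racemate. This is without consequence because its only stereocentre (C3) becomes sp2 in step 13.

## Route

Step 1
Reactants: 1 phloroglucinol
Product: 2 3,5-bis(methoxymethoxy)phenol
Conditions: MOMCl (2.0 equiv), iPr2NEt, DMF, 0 °C → rt
Reagents that add atoms: chloromethyl methyl ether, COCCl
Why: O-alkylation of the phenoxide with a hard chloromethyl ether; the three hydroxyls are equivalent, so two equivalents should give the bis-ether as the main statistical product, separable by polarity from the mono- and tris-ethers.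

Step 2
Reactants: 2 3,5-bis(methoxymethoxy)phenol
Product: 3 [3,5-bis(methoxymethoxy)phenoxy]triisopropylsilane
Conditions: TIPSCl, imidazole, DMF, rt
Reagents that add atoms: chlorotriisopropylsilane, CC(C)[Si](Cl)(C(C)C)C(C)C
Why: Standard phenol silylation; the TIPS ether is chosen because it resists attack by n-BuLi in step 3 and does not direct metalation.

Step 3
Reactants: 3 [3,5-bis(methoxymethoxy)phenoxy]triisopropylsilane; 4 prenyl bromide
Product: 6 [3,5-bis(methoxymethoxy)-4-(3-methylbut-2-enyl)phenoxy]triisopropylsilane, via aryllithium 5 (not isolated)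
Conditions: n-BuLi, THF, 0 °C; then CuI (10 mol %), 4, −78 °C → rt
Reagents that add atoms: prenyl bromide 4, CC(C)=CCBr
Why: Directed ortho-metalation at the C–H between the two MOM ethers, the only site with two chelating oxygens; copper-assisted SN2 alkylation at the primary carbon of 4 should give the linear prenyl arene.

Step 4
Reactants: 6 [3,5-bis(methoxymethoxy)-4-(3-methylbut-2-enyl)phenoxy]triisopropylsilane
Product: 7 3,5-bis(methoxymethoxy)-4-(3-methylbut-2-enyl)phenol
Conditions: Bu4NF, THF, 0 °C; aq. NH4Cl
Reagents that add atoms: none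
Why: Fluoride desilylation driven by the Si–F bond; MOM ethers and the alkene are inert.

Step 5
Reactants: 7 3,5-bis(methoxymethoxy)-4-(3-methylbut-2-enyl)phenol
Product: 8 2-iodo-3,5-bis(methoxymethoxy)-4-(3-methylbut-2-enyl)phenol
Conditions: I2 (1.05 equiv), NaHCO3, THF/H2O, 0 °C
Reagents that add atoms: iodine, I-I
Why: Electrophilic aromatic iodination of a phenoxide; the two ortho carbons are equivalent and the para carbon is blocked, the hydroxyl is para to the prenyl group so iodoetherification is impossible, and the phenoxide should outrun the trisubstituted alkene.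

Step 6
Reactants: 8 2-iodo-3,5-bis(methoxymethoxy)-4-(3-methylbut-2-enyl)phenol
Product: 9 tert-butyl[2-iodo-3,5-bis(methoxymethoxy)-4-(3-methylbut-2-enyl)phenoxy]dimethylsilane
Conditions: TBSCl, imidazole, DMF, rt
Reagents that add atoms: tert-butylchlorodimethylsilane, CC(C)(C)[Si](C)(C)Cl
Why: Phenol silylation; TBS is small enough to sit beside iodine and can be removed at 0 °C next to an enone in step 12.

Step 7
Reactants: 10 3-bromo-4,5-dihydroxybenzaldehyde
Product: 11 3-bromo-4,5-bis(methoxymethoxy)benzaldehyde
Conditions: MOMCl (3 equiv), iPr2NEt, CH2Cl2, 0 °C → rt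
Reagents that add atoms: chloromethyl methyl ether, COCCl
Why: Exhaustive O-alkylation of both catechol hydroxyls; no differentiation within the catechol is needed.

Step 8
Reactants: 11 3-bromo-4,5-bis(methoxymethoxy)benzaldehyde; 12 tributyl(3-methylbut-2-enyl)stannane
Product: 13 3,4-bis(methoxymethoxy)-5-(3-methylbut-2-enyl)benzaldehyde
Conditions: 12 (1.3 equiv), Pd(PPh3)4 (5 mol %), DMF, 100 °C
Reagents that add atoms: tributyl(3-methylbut-2-enyl)stannane 12, CC(C)=CC[Sn](CCCC)(CCCC)CCCC
Why: Stille coupling: oxidative addition into the C–Br bond, transfer of the allyl group from tin and reductive elimination at the less substituted terminus should give the linear prenyl arene; the aldehyde is tolerated.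

Step 9
Reactants: 13 3,4-bis(methoxymethoxy)-5-(3-methylbut-2-enyl)benzaldehyde; 14 dimethyl (1-diazo-2-oxopropyl)phosphonate
Product: 15 5-ethynyl-1,2-bis(methoxymethoxy)-3-(3-methylbut-2-enyl)benzene
Conditions: 14 (1.3 equiv), K2CO3, MeOH, rt
Reagents that add atoms: dimethyl (1-diazo-2-oxopropyl)phosphonate 14, COP(=O)(OC)C(=[N+]=[N-])C(C)=O
Why: Seyferth–Gilbert homologation in the Ohira–Bestmann form: methanolysis releases the diazomethylphosphonate anion, which olefinates the aldehyde; loss of nitrogen and a 1,2-hydrogen shift give the terminal alkyne under conditions that spare the MOM ethers.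

Step 10
Reactants: 15 5-ethynyl-1,2-bis(methoxymethoxy)-3-(3-methylbut-2-enyl)benzene; 16 bis(pinacolato)diboron
Product: 17 2-{1-[3,4-bis(methoxymethoxy)-5-(3-methylbut-2-enyl)phenyl]ethenyl}-4,4,5,5-tetramethyl-1,3,2-dioxaborolane
Conditions: 16 (1.1 equiv), CuCl (5 mol %), 1,3-bis(2,4,6-trimethylphenyl)imidazolinium chloride (5 mol %), NaOtBu (20 mol %), MeOH (2 equiv), THF, −50 → −15 °C
Reagents that add atoms: bis(pinacolato)diboron 16, CC1(C)OB(OC1(C)C)B1OC(C)(C)C(C)(C)O1
Why: Copper-catalysed borylcupration of a terminal aryl alkyne; with an N-aryl carbene on monovalent copper the boryl group should go to the internal carbon (CuCl with phosphine ligands would give the linear isomer), and methanol protonates the C–Cu bond; the prenyl alkene is not attacked.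

Step 11
Reactants: 9 tert-butyl[2-iodo-3,5-bis(methoxymethoxy)-4-(3-methylbut-2-enyl)phenoxy]dimethylsilane; 17 2-{1-[3,4-bis(methoxymethoxy)-5-(3-methylbut-2-enyl)phenyl]ethenyl}-4,4,5,5-tetramethyl-1,3,2-dioxaborolane; 18 carbon monoxide
Product: 19 1-[6-(tert-butyldimethylsilyloxy)-2,4-bis(methoxymethoxy)-3-(3-methylbut-2-enyl)phenyl]-2-[3,4-bis(methoxymethoxy)-5-(3-methylbut-2-enyl)phenyl]prop-2-en-1-one
Conditions: 18 (1 atm), PdCl2(PPh3)2 (5 mol %), K2CO3 (3 equiv), anisole, 80 °C
Reagents that add atoms: carbon monoxide 18, [C-]#[O+]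
Why: The divalent precatalyst is reduced in the flask to zerovalent palladium, which inserts into the C–I bond of 9; carbon monoxide 18 then migrates into the aryl–palladium bond to give an aroylpalladium iodide, carbonate-assisted transmetalation with 17 delivers the 1-arylvinyl group, and reductive elimination forms C4–C3, so both bonds to C4 are made in one catalytic cycle. The closest known reaction type is the carbonylative Suzuki–Miyaura coupling of aryl iodides, including di-ortho-substituted ones, with organoboron reagents to give unsymmetrical ketones. No ring is closed and no stereocentre is formed. The selectivity needed is insertion of 18 before transmetalation: the two ortho oxygen substituents and the electron-rich ring of 9 slow direct alkenyl transfer to the arylpalladium species while favouring migratory insertion, and the atmosphere of 18 keeps that species saturated. The silyl ether on the future O1 keeps a phenoxide from attacking the aroylpalladium intermediate, and the MOM ethers and prenyl alkenes are inert to solid carbonate. The enone 19 is shielded at its carbonyl by the two ortho substituents and should survive, but it is best taken into step 12 without storage.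

Step 12
Reactants: 19 1-[6-(tert-butyldimethylsilyloxy)-2,4-bis(methoxymethoxy)-3-(3-methylbut-2-enyl)phenyl]-2-[3,4-bis(methoxymethoxy)-5-(3-methylbut-2-enyl)phenyl]prop-2-en-1-one
Product: 21 5,7-bis(methoxymethoxy)-3-[3,4-bis(methoxymethoxy)-5-(3-methylbut-2-enyl)phenyl]-6-(3-methylbut-2-enyl)-2,3-dihydro-4H-chromen-4-one (racemic), via hydroxyaryl enone 20 (not isolated)
Conditions: Bu4NF, THF, 0 °C → rt; aq. NH4Cl
Reagents that add atoms: none
Why: Fluoride cleaves the aryl silyl ether, and the phenoxide of 20 adds to the enone terminus in a 6-endo-trig oxa-Michael closure that forms O1–C2; protonation of the enolate sets C3 without control, which does not matter because C3 is planarised in step 13.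

Step 13
Reactants: 21 5,7-bis(methoxymethoxy)-3-[3,4-bis(methoxymethoxy)-5-(3-methylbut-2-enyl)phenyl]-6-(3-methylbut-2-enyl)-2,3-dihydro-4H-chromen-4-one
Product: 22 {5,7-bis(methoxymethoxy)-3-[3,4-bis(methoxymethoxy)-5-(3-methylbut-2-enyl)phenyl]-6-(3-methylbut-2-enyl)-2H-chromen-4-yl}oxy(trimethyl)silane
Conditions: Me3SiCl, then LiN(SiMe3)2, THF, −78 °C (in situ trap); used crude
Reagents that add atoms: chlorotrimethylsilane, C[Si](C)(C)Cl
Why: Deprotonation at C3, the only enolisable position and activated by the aryl group, with immediate O-silylation; trapping in situ keeps the enolate lifetime short and so limits reversible E1cB opening of ring C.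

Step 14
Reactants: 22 {5,7-bis(methoxymethoxy)-3-[3,4-bis(methoxymethoxy)-5-(3-methylbut-2-enyl)phenyl]-6-(3-methylbut-2-enyl)-2H-chromen-4-yl}oxy(trimethyl)silane
Product: 23 5,7-bis(methoxymethoxy)-3-[3,4-bis(methoxymethoxy)-5-(3-methylbut-2-enyl)phenyl]-6-(3-methylbut-2-enyl)-4H-chromen-4-one
Conditions: Pd(OAc)2 (1.1 equiv), MeCN, rt
Reagents that add atoms: none
Why: Saegusa–Ito oxidation: silicon-to-palladium exchange gives a palladium enolate bound at C3, and beta-hydride elimination from C2, the only carbon with beta hydrogens, forms the C2=C3 bond; the conditions are neutral and at room temperature, so the prenyl alkenes and MOM ethers should be untouched.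

Step 15
Reactants: 23 5,7-bis(methoxymethoxy)-3-[3,4-bis(methoxymethoxy)-5-(3-methylbut-2-enyl)phenyl]-6-(3-methylbut-2-enyl)-4H-chromen-4-one
Product: 24 isoangustone A
Conditions: 3 M aq. HCl, MeOH, 45 °C, degassed
Reagents that add atoms: none
Why: Acid-catalysed acetal solvolysis of the four aryl MOM ethers, the C5 ether being assisted by the neighbouring carbonyl; moderate temperature and short reaction time are meant to keep the freed phenols from adding to the prenyl alkenes, and degassing protects the catechol.

## Compound list

1 | phloroglucinol (benzene-1,3,5-triol) | Oc1cc(O)cc(O)c1 | starting material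
2 | 3,5-bis(methoxymethoxy)phenol | COCOc1cc(O)cc(OCOC)c1 | intermediate
3 | [3,5-bis(methoxymethoxy)phenoxy]triisopropylsilane | COCOc1cc(OCOC)cc(O[Si](C(C)C)(C(C)C)C(C)C)c1 | intermediate
4 | prenyl bromide (1-bromo-3-methylbut-2-ene) | CC(C)=CCBr | starting material
5 | [2,6-bis(methoxymethoxy)-4-(triisopropylsilyloxy)phenyl]lithium | COCOc1cc(O[Si](C(C)C)(C(C)C)C(C)C)cc(OCOC)c1[Li] | intermediate (not isolated)
6 | [3,5-bis(methoxymethoxy)-4-(3-methylbut-2-enyl)phenoxy]triisopropylsilane | CC(C)=CCc1c(OCOC)cc(O[Si](C(C)C)(C(C)C)C(C)C)cc1OCOC | intermediate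
7 | 3,5-bis(methoxymethoxy)-4-(3-methylbut-2-enyl)phenol | CC(C)=CCc1c(OCOC)cc(O)cc1OCOC | intermediate
8 | 2-iodo-3,5-bis(methoxymethoxy)-4-(3-methylbut-2-enyl)phenol | CC(C)=CCc1c(OCOC)cc(O)c(I)c1OCOC | intermediate
9 | tert-butyl[2-iodo-3,5-bis(methoxymethoxy)-4-(3-methylbut-2-enyl)phenoxy]dimethylsilane | CC(C)=CCc1c(OCOC)cc(O[Si](C)(C)C(C)(C)C)c(I)c1OCOC | intermediate
10 | 3-bromo-4,5-dihydroxybenzaldehyde | O=Cc1cc(O)c(O)c(Br)c1 | starting material
11 | 3-bromo-4,5-bis(methoxymethoxy)benzaldehyde | O=Cc1cc(OCOC)c(OCOC)c(Br)c1 | intermediate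
12 | tributyl(3-methylbut-2-enyl)stannane | CC(C)=CC[Sn](CCCC)(CCCC)CCCC | starting material
13 | 3,4-bis(methoxymethoxy)-5-(3-methylbut-2-enyl)benzaldehyde | O=Cc1cc(CC=C(C)C)c(OCOC)c(OCOC)c1 | intermediate
14 | dimethyl (1-diazo-2-oxopropyl)phosphonate | COP(=O)(OC)C(=[N+]=[N-])C(C)=O | starting material
15 | 5-ethynyl-1,2-bis(methoxymethoxy)-3-(3-methylbut-2-enyl)benzene | C#Cc1cc(CC=C(C)C)c(OCOC)c(OCOC)c1 | intermediate
16 | bis(pinacolato)diboron | CC1(C)OB(OC1(C)C)B1OC(C)(C)C(C)(C)O1 | starting material
17 | 2-{1-[3,4-bis(methoxymethoxy)-5-(3-methylbut-2-enyl)phenyl]ethenyl}-4,4,5,5-tetramethyl-1,3,2-dioxaborolane | C=C(B1OC(C)(C)C(C)(C)O1)c1cc(CC=C(C)C)c(OCOC)c(OCOC)c1 | intermediate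
18 | carbon monoxide | [C-]#[O+] | starting material
19 | 1-[6-(tert-butyldimethylsilyloxy)-2,4-bis(methoxymethoxy)-3-(3-methylbut-2-enyl)phenyl]-2-[3,4-bis(methoxymethoxy)-5-(3-methylbut-2-enyl)phenyl]prop-2-en-1-one | C=C(C(=O)c1c(O[Si](C)(C)C(C)(C)C)cc(OCOC)c(CC=C(C)C)c1OCOC)c1cc(CC=C(C)C)c(OCOC)c(OCOC)c1 | intermediate
20 | 1-[6-hydroxy-2,4-bis(methoxymethoxy)-3-(3-methylbut-2-enyl)phenyl]-2-[3,4-bis(methoxymethoxy)-5-(3-methylbut-2-enyl)phenyl]prop-2-en-1-one (present as its tetrabutylammonium phenoxide) | C=C(C(=O)c1c(O)cc(OCOC)c(CC=C(C)C)c1OCOC)c1cc(CC=C(C)C)c(OCOC)c(OCOC)c1 | intermediate (not isolated)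
21 | 5,7-bis(methoxymethoxy)-3-[3,4-bis(methoxymethoxy)-5-(3-methylbut-2-enyl)phenyl]-6-(3-methylbut-2-enyl)-2,3-dihydro-4H-chromen-4-one (racemic at C3) | O=C1C(c2cc(CC=C(C)C)c(OCOC)c(OCOC)c2)COc2cc(OCOC)c(CC=C(C)C)c(OCOC)c21 | intermediate
22 | {5,7-bis(methoxymethoxy)-3-[3,4-bis(methoxymethoxy)-5-(3-methylbut-2-enyl)phenyl]-6-(3-methylbut-2-enyl)-2H-chromen-4-yl}oxy(trimethyl)silane | C[Si](C)(C)OC1=C(c2cc(CC=C(C)C)c(OCOC)c(OCOC)c2)COc2cc(OCOC)c(CC=C(C)C)c(OCOC)c21 | intermediate
23 | 5,7-bis(methoxymethoxy)-3-[3,4-bis(methoxymethoxy)-5-(3-methylbut-2-enyl)phenyl]-6-(3-methylbut-2-enyl)-4H-chromen-4-one | O=c1c(-c2cc(CC=C(C)C)c(OCOC)c(OCOC)c2)coc2cc(OCOC)c(CC=C(C)C)c(OCOC)c12 | intermediate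
24 | isoangustone A, 3-[3,4-dihydroxy-5-(3-methylbut-2-enyl)phenyl]-5,7-dihydroxy-6-(3-methylbut-2-enyl)-4H-chromen-4-one | CC(C)=CCc1cc(-c2coc3cc(O)c(CC=C(C)C)c(O)c3c2=O)cc(O)c1O | target

## Step count and risks

Total: 15 steps. Longest linear sequence: 11 steps (steps 1 to 6 and 11 to 15). The ring B branch (steps 7 to 10) joins at step 11.

**Step 11 (key step).**
- What may go wrong: the alkenyl transfer from the alpha-branched boronate to the crowded aroylpalladium species may be slow, so the catalyst stalls and the boronate is lost by protodeboronation. Direct coupling without insertion of 18 and base-induced oligomerisation of the enone are further losses.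
- Fallback: a deoxybenzoin route that sets out from 15 and 9 and returns at 23, so that steps 12 to 14 are not needed. Hydroboration of 15 with dicyclohexylborane (THF, 0 °C) should give (E)-dicyclohexyl{2-[3,4-bis(methoxymethoxy)-5-(3-methylbut-2-enyl)phenyl]ethenyl}borane F1, oxidised in the same flask with NaBO3·4H2O to 2-[3,4-bis(methoxymethoxy)-5-(3-methylbut-2-enyl)phenyl]acetaldehyde F2. Iodine–magnesium exchange on 9 with iPrMgCl·LiCl (THF, −20 °C) gives [6-(tert-butyldimethylsilyloxy)-2,4-bis(methoxymethoxy)-3-(3-methylbut-2-enyl)phenyl]magnesium chloride F3. Addition of F3 to F2 in the presence of LaCl3·2LiCl at −78 °C, which suppresses enolisation, gives the racemic carbinol 1-[6-(tert-butyldimethylsilyloxy)-2,4-bis(methoxymethoxy)-3-(3-methylbut-2-enyl)phenyl]-2-[3,4-bis(methoxymethoxy)-5-(3-methylbut-2-enyl)phenyl]ethanol F4. Dess–Martin oxidation gives the corresponding ethanone F5, and Bu4NF gives the 2-hydroxydeoxybenzoin 1-[6-hydroxy-2,4-bis(methoxymethoxy)-3-(3-methylbut-2-enyl)phenyl]-2-[3,4-bis(methoxymethoxy)-5-(3-methylbut-2-enyl)phenyl]ethanone F6. Heating F6 with N,N-dimethylformamide dimethyl acetal (toluene, 90 °C) forms the enaminone 3-(dimethylamino)-1-[6-hydroxy-2,4-bis(methoxymethoxy)-3-(3-methylbut-2-enyl)phenyl]-2-[3,4-bis(methoxymethoxy)-5-(3-methylbut-2-enyl)phenyl]prop-2-en-1-one F7, which closes ring C by addition–elimination to give 23.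

**Step 10.**
- What may go wrong: erosion of regiocontrol in the borylcupration. The alkyne is made electron-rich by the para oxygen, and the preference for boron at the internal carbon falls as the aryl group becomes more electron-rich.
- Fallback: from 13 to 17 through an enol triflate. MeMgBr (THF, 0 °C) gives racemic 1-[3,4-bis(methoxymethoxy)-5-(3-methylbut-2-enyl)phenyl]ethanol F8. MnO2 (CH2Cl2) gives 1-[3,4-bis(methoxymethoxy)-5-(3-methylbut-2-enyl)phenyl]ethanone F9. KN(SiMe3)2 and PhNTf2 (THF, −78 °C) give 1-[3,4-bis(methoxymethoxy)-5-(3-methylbut-2-enyl)phenyl]ethenyl trifluoromethanesulfonate F10. Miyaura borylation of F10 with 16 (PdCl2(PPh3)2, PPh3, KOPh, toluene, 50 °C) places boron at the required carbon and gives 17.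

**Step 8.**
- What may go wrong: allylic transposition during transfer from tin, which would attach the tertiary carbon of the allyl unit to the ring, and migration of the double bond into conjugation at 100 °C.
- Fallback: from 11 to 13 in two steps. Stille coupling of 11 with allyltributylstannane (Pd(PPh3)4, toluene, 100 °C), where transposition changes nothing, gives 3,4-bis(methoxymethoxy)-5-(prop-2-enyl)benzaldehyde F11. Cross-metathesis of F11 with excess 2-methylbut-2-ene and the second-generation Grubbs catalyst RuCl2(=CHPh)(PCy3)(H2IMes) (CH2Cl2, 40 °C) gives 13.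

**Step 14.**
- What may go wrong: slow beta-hydride elimination from a palladium enolate at a fully substituted carbon, so that protodesilylation returns 21. With a stoichiometric divalent palladium salt, coordination to the prenyl alkenes may also compete.
- Fallback: from 21 to 23 by selenoxide elimination. LiN(SiMe3)2 and PhSeCl (THF, −78 °C) give 5,7-bis(methoxymethoxy)-3-[3,4-bis(methoxymethoxy)-5-(3-methylbut-2-enyl)phenyl]-6-(3-methylbut-2-enyl)-3-(phenylselanyl)-2,3-dihydro-4H-chromen-4-one F12. NaIO4 with NaHCO3 (THF/MeOH/H2O, rt) gives the selenoxide 5,7-bis(methoxymethoxy)-3-[3,4-bis(methoxymethoxy)-5-(3-methylbut-2-enyl)phenyl]-6-(3-methylbut-2-enyl)-3-(phenylseleninyl)-2,3-dihydro-4H-chromen-4-one F13, which undergoes syn elimination towards C2, the only carbon with beta hydrogens, to give 23.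

**Step 15.**
- What may go wrong: acid-catalysed addition of a freed phenol to its neighbouring prenyl alkene (chroman formation), Markovnikov addition of solvent to the alkenes, or incomplete cleavage if the acid is kept mild.
- Fallback: from 23 to 24 without protic acid. Me3SiOTf and 2,2'-bipyridyl (MeCN, 0 °C) exchange the aryl MOM ethers for silyl ethers and give 3-[5-(3-methylbut-2-enyl)-3,4-bis(trimethylsilyloxy)phenyl]-6-(3-methylbut-2-enyl)-5,7-bis(trimethylsilyloxy)-4H-chromen-4-one F14. Addition of water at rt hydrolyses F14 to 24.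

## Further compounds

F1 | step 11 | (E)-dicyclohexyl{2-[3,4-bis(methoxymethoxy)-5-(3-methylbut-2-enyl)phenyl]ethenyl}borane | CC(C)=CCc1cc(/C=C/B(C2CCCCC2)C2CCCCC2)cc(OCOC)c1OCOC
F2 | step 11 | 2-[3,4-bis(methoxymethoxy)-5-(3-methylbut-2-enyl)phenyl]acetaldehyde | CC(C)=CCc1cc(CC=O)cc(OCOC)c1OCOC
F3 | step 11 | [6-(tert-butyldimethylsilyloxy)-2,4-bis(methoxymethoxy)-3-(3-methylbut-2-enyl)phenyl]magnesium chloride | CC(C)=CCc1c(OCOC)cc(O[Si](C)(C)C(C)(C)C)c([Mg]Cl)c1OCOC
F4 | step 11 | 1-[6-(tert-butyldimethylsilyloxy)-2,4-bis(methoxymethoxy)-3-(3-methylbut-2-enyl)phenyl]-2-[3,4-bis(methoxymethoxy)-5-(3-methylbut-2-enyl)phenyl]ethanol (racemic) | CC(C)=CCc1cc(CC(O)c2c(O[Si](C)(C)C(C)(C)C)cc(OCOC)c(CC=C(C)C)c2OCOC)cc(OCOC)c1OCOC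
F5 | step 11 | 1-[6-(tert-butyldimethylsilyloxy)-2,4-bis(methoxymethoxy)-3-(3-methylbut-2-enyl)phenyl]-2-[3,4-bis(methoxymethoxy)-5-(3-methylbut-2-enyl)phenyl]ethanone | CC(C)=CCc1cc(CC(=O)c2c(O[Si](C)(C)C(C)(C)C)cc(OCOC)c(CC=C(C)C)c2OCOC)cc(OCOC)c1OCOC
F6 | step 11 | 1-[6-hydroxy-2,4-bis(methoxymethoxy)-3-(3-methylbut-2-enyl)phenyl]-2-[3,4-bis(methoxymethoxy)-5-(3-methylbut-2-enyl)phenyl]ethanone | CC(C)=CCc1cc(CC(=O)c2c(O)cc(OCOC)c(CC=C(C)C)c2OCOC)cc(OCOC)c1OCOC
F7 | step 11 | 3-(dimethylamino)-1-[6-hydroxy-2,4-bis(methoxymethoxy)-3-(3-methylbut-2-enyl)phenyl]-2-[3,4-bis(methoxymethoxy)-5-(3-methylbut-2-enyl)phenyl]prop-2-en-1-one (alkene geometry not fixed) | CN(C)C=C(C(=O)c1c(O)cc(OCOC)c(CC=C(C)C)c1OCOC)c1cc(CC=C(C)C)c(OCOC)c(OCOC)c1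
F8 | step 10 | 1-[3,4-bis(methoxymethoxy)-5-(3-methylbut-2-enyl)phenyl]ethanol (racemic) | CC(O)c1cc(CC=C(C)C)c(OCOC)c(OCOC)c1
F9 | step 10 | 1-[3,4-bis(methoxymethoxy)-5-(3-methylbut-2-enyl)phenyl]ethanone | CC(=O)c1cc(CC=C(C)C)c(OCOC)c(OCOC)c1
F10 | step 10 | 1-[3,4-bis(methoxymethoxy)-5-(3-methylbut-2-enyl)phenyl]ethenyl trifluoromethanesulfonate | C=C(OS(=O)(=O)C(F)(F)F)c1cc(CC=C(C)C)c(OCOC)c(OCOC)c1
F11 | step 8 | 3,4-bis(methoxymethoxy)-5-(prop-2-enyl)benzaldehyde | C=CCc1cc(C=O)cc(OCOC)c1OCOC
F12 | step 14 | 5,7-bis(methoxymethoxy)-3-[3,4-bis(methoxymethoxy)-5-(3-methylbut-2-enyl)phenyl]-6-(3-methylbut-2-enyl)-3-(phenylselanyl)-2,3-dihydro-4H-chromen-4-one (racemic) | O=C1C(c2cc(CC=C(C)C)c(OCOC)c(OCOC)c2)([Se]c2ccccc2)COc2cc(OCOC)c(CC=C(C)C)c(OCOC)c21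
F13 | step 14 | 5,7-bis(methoxymethoxy)-3-[3,4-bis(methoxymethoxy)-5-(3-methylbut-2-enyl)phenyl]-6-(3-methylbut-2-enyl)-3-(phenylseleninyl)-2,3-dihydro-4H-chromen-4-one (mixture of diastereomers) | O=C1C(c2cc(CC=C(C)C)c(OCOC)c(OCOC)c2)([Se](=O)c2ccccc2)COc2cc(OCOC)c(CC=C(C)C)c(OCOC)c21
F14 | step 15 | 3-[5-(3-methylbut-2-enyl)-3,4-bis(trimethylsilyloxy)phenyl]-6-(3-methylbut-2-enyl)-5,7-bis(trimethylsilyloxy)-4H-chromen-4-one | CC(C)=CCc1cc(-c2coc3cc(O[Si](C)(C)C)c(CC=C(C)C)c(O[Si](C)(C)C)c3c2=O)cc(O[Si](C)(C)C)c1O[Si](C)(C)C
A1 | alternative 1 | (E)-3-(dimethylamino)-1-[6-hydroxy-2,4-bis(methoxymethoxy)-3-(3-methylbut-2-enyl)phenyl]prop-2-en-1-one | CN(C)/C=C/C(=O)c1c(O)cc(OCOC)c(CC=C(C)C)c1OCOC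
A2 | alternative 1 | 3-(3-methylbut-2-enyl)benzene-1,2-diol | CC(C)=CCc1cccc(O)c1O
A3 | alternative 1 | 3-(3-methylbut-2-enyl)cyclohexa-3,5-diene-1,2-dione | CC(C)=CCC1=CC=CC(=O)C1=O
A4 | alternative 1 | 5,7-di-O-methoxymethyl isoangustone A | CC(C)=CCc1cc(-c2coc3cc(OCOC)c(CC=C(C)C)c(OCOC)c3c2=O)cc(O)c1O
A5 | alternative 2 | 7-(methoxymethoxy)-3-[3-(methoxymethoxy)-4-(2-methylbut-3-en-2-yloxy)phenyl]-5-(2-methylbut-3-en-2-yloxy)-4H-chromen-4-one | C=CC(C)(C)Oc1ccc(-c2coc3cc(OCOC)cc(OC(C)(C)C=C)c3c2=O)cc1OCOC
A6 | alternative 2 | 7,3'-di-O-methoxymethyl isoangustone A | CC(C)=CCc1cc(-c2coc3cc(OCOC)c(CC=C(C)C)c(O)c3c2=O)cc(OCOC)c1O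
A7 | alternative 3 | 5,7-bis(methoxymethoxy)-2,2-dimethyl-6-(3-methylbut-2-enyl)-4H-1,3-benzodioxin-4-one | CC1(C)OC(=O)c2c(O1)cc(OCOC)c(CC=C(C)C)c2OCOC
A8 | alternative 3 | 3,5-bis(methoxymethoxy)-4-(3-methylbut-2-enyl)-6-(oxomethylidene)cyclohexa-2,4-dien-1-one | O=C=C1C(=O)C=C(OCOC)C(CC=C(C)C)=C1OCOC
A9 | alternative 3 | (E)-5-(2-methoxyethenyl)-1,2-bis(methoxymethoxy)-3-(3-methylbut-2-enyl)benzene | CO/C=C/c1cc(CC=C(C)C)c(OCOC)c(OCOC)c1
A10 | alternative 3 | trans-2-methoxy-5,7-bis(methoxymethoxy)-3-[3,4-bis(methoxymethoxy)-5-(3-methylbut-2-enyl)phenyl]-6-(3-methylbut-2-enyl)-2,3-dihydro-4H-chromen-4-one (racemic, one enantiomer drawn) | CO[C@@H]1Oc2cc(OCOC)c(CC=C(C)C)c(OCOC)c2C(=O)[C@H]1c1cc(CC=C(C)C)c(OCOC)c(OCOC)c1
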